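**Plan**

- Retrosynthesis: the two isopropyl–oxygen bonds of a 5,7-di-O-isopropyl ether are cut first, then O1–C8a of ring B (the 5,7-dioxygenated coumarin), which leads back to an E-cinnamic acid.
- That acid is cut at the C3=C4 bond of its side chain to an aryl aldehyde and malonic acid, and the diaryl ether C8(ring B)–O bond is cut to 5-bromo-2,4-diisopropoxybenzaldehyde and 8-hydroxy-7-methoxycoumarin.
- Forward: ring A is bought intact; the ether is joined first, the three-carbon acid chain is added, the B pyranone is closed last by photo-oxidative lactonisation, and the isopropyl groups are removed.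
- Enabling feature: in ring B, O1 sits on C8a, next to the ether carbon C8, and C8a is the only hydrogen-bearing ortho carbon of the acrylic acid on C4a. O1 can therefore arrive last, and the bromide used for the ether carries a single ortho substituent.
- Stereochemistry: the target has no stereocentre; the only stereo-element on the route is the E-alkene of the acid, which the key step itself inverts to Z before closure.

Key step: step 4

Remark: the target has no stereocentre and no hindered axis, so it is achiral and "single enantiomer" reduces to the constitution shown; 1, 3 and 5 are taken as catalogue compounds.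

**Route**

Step 1
Reactants: 1 5-bromo-2,4-dihydroxybenzaldehyde
Product: 2 5-bromo-2,4-diisopropoxybenzaldehyde
Conditions: i-PrBr (4 equiv), K2CO3, DMF, 70 °C
Reagents that add atoms: 2-bromopropane, CC(C)Br
Why: Williamson ether synthesis, in which carbonate deprotonates both phenols and the phenoxides displace bromide from the secondary halide (excess halide and warming carry the hydrogen-bonded 2-OH to completion), while the aryl bromide and the non-enolisable aldehyde are untouched.

Step 2
Reactants: 2 5-bromo-2,4-diisopropoxybenzaldehyde, 3 8-hydroxy-7-methoxy-2H-chromen-2-one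
Product: 4 2,4-diisopropoxy-5-[(7-methoxy-2-oxo-2H-chromen-8-yl)oxy]benzaldehyde
Conditions: CuI (10 mol%), picolinic acid (20 mol%), K3PO4, DMSO, 90 °C
Reagents that add atoms: none
Why: Ullmann-type copper-catalysed diaryl ether synthesis with picolinic acid as ligand, a system suited to ortho-substituted phenols; the bromide has only one ortho substituent because O1 of ring B is still absent, and anhydrous phosphate should leave the lactone of 3 and the aldehyde intact.

Step 3
Reactants: 4 2,4-diisopropoxy-5-[(7-methoxy-2-oxo-2H-chromen-8-yl)oxy]benzaldehyde, 5 malonic acid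
Product: 7 (E)-3-{2,4-diisopropoxy-5-[(7-methoxy-2-oxo-2H-chromen-8-yl)oxy]phenyl}prop-2-enoic acid, via arylidenemalonic acid 6 (not isolated)
Conditions: pyridine, piperidine (0.1 equiv), 90 °C; then cold dil. HCl
Reagents that add atoms: none
Why: Knoevenagel–Doebner condensation, in which the arylidenemalonic acid loses CO2 in hot pyridine to give the thermodynamically preferred E-acid, the amine being present only in catalytic amount and as its malonate salt so that the A-ring lactone should not be opened.

Step 4
Reactants: 7 (E)-3-{2,4-diisopropoxy-5-[(7-methoxy-2-oxo-2H-chromen-8-yl)oxy]phenyl}prop-2-enoic acid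
Product: 9 5,7-diisopropoxy-8-[(7-methoxy-2-oxo-2H-chromen-8-yl)oxy]-2H-chromen-2-one, via Z-cinnamic acid 8 (not isolated)
Conditions: (−)-riboflavin (5 mol%), O2 (1 atm), MeCN/MeOH 1:1, 402 nm LEDs, rt
Reagents that add atoms: none
Why: Excited riboflavin first transfers triplet energy to the E-acid, which relaxes to the Z-acid 8 and brings the carboxyl group next to C8a; a second excited flavin then removes one electron from the 1,2,4-trioxygenated arene, the carboxylate oxygen adds to C8a of the radical cation, and loss of a further electron and a proton restores aromaticity, the reduced flavin being reoxidised by O2. The closest known reaction type is the riboflavin-photocatalysed E-to-Z isomerisation and oxidative cyclisation of cinnamic acids to coumarins, used here on a new substrate. The B pyranone closes by O1–C8a bond formation in a six-membered mode (6-endo with respect to the C4a–C8a bond of the arene), and no stereocentre is formed. The step needs site selectivity for C8a–H over ipso attack at the isopropoxy-bearing C5: C8a is the only hydrogen-bearing ortho carbon and only its adduct can rearomatise by simple proton loss, whereas an ipso adduct would have to expel a secondary alkyl group and should revert. It also needs chemoselectivity between the two halves: at 402 nm only the flavin absorbs, the A-ring coumarin lies too high in triplet energy to be sensitised and is too electron-poor to be oxidised, and the same should protect the product from over-oxidation.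

Step 5
Reactants: 9 5,7-diisopropoxy-8-[(7-methoxy-2-oxo-2H-chromen-8-yl)oxy]-2H-chromen-2-one
Product: 10 5,7-dihydroxy-8-[(7-methoxy-2-oxo-2H-chromen-8-yl)oxy]-2H-chromen-2-one
Conditions: BCl3 (1 M in CH2Cl2, 5 equiv), CH2Cl2, −78 → 0 °C; then H2O
Reagents that add atoms: none
Why: Lewis-acid ether dealkylation, in which BCl3 ionises the secondary isopropyl–oxygen bonds (giving 2-chloropropane) far faster than the primary methyl–oxygen bond, so both isopropyl ethers should fall while the 7-methoxy group, the diaryl ether and both lactones remain.

**Compound list**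

1 | 5-bromo-2,4-dihydroxybenzaldehyde | O=Cc1cc(Br)c(O)cc1O | starting material
2 | 5-bromo-2,4-diisopropoxybenzaldehyde | O=Cc1cc(Br)c(OC(C)C)cc1OC(C)C | intermediate
3 | 8-hydroxy-7-methoxy-2H-chromen-2-one (daphnetin 7-methyl ether) | COc1ccc2ccc(=O)oc2c1O | starting material
4 | 2,4-diisopropoxy-5-[(7-methoxy-2-oxo-2H-chromen-8-yl)oxy]benzaldehyde | COc1ccc2ccc(=O)oc2c1Oc1cc(C=O)c(OC(C)C)cc1OC(C)C | intermediate
5 | malonic acid (propanedioic acid) | OC(=O)CC(=O)O | starting material
6 | 2-{2,4-diisopropoxy-5-[(7-methoxy-2-oxo-2H-chromen-8-yl)oxy]benzylidene}malonic acid (arylidenemalonic acid, not isolated) | COc1ccc2ccc(=O)oc2c1Oc1cc(C=C(C(=O)O)C(=O)O)c(OC(C)C)cc1OC(C)C | intermediate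
7 | (E)-3-{2,4-diisopropoxy-5-[(7-methoxy-2-oxo-2H-chromen-8-yl)oxy]phenyl}prop-2-enoic acid | COc1ccc2ccc(=O)oc2c1Oc1cc(/C=C/C(=O)O)c(OC(C)C)cc1OC(C)C | intermediate
8 | (Z)-3-{2,4-diisopropoxy-5-[(7-methoxy-2-oxo-2H-chromen-8-yl)oxy]phenyl}prop-2-enoic acid (Z-cinnamic acid, not isolated) | COc1ccc2ccc(=O)oc2c1Oc1cc(/C=C\C(=O)O)c(OC(C)C)cc1OC(C)C | intermediate
9 | 5,7-diisopropoxy-8-[(7-methoxy-2-oxo-2H-chromen-8-yl)oxy]-2H-chromen-2-one | COc1ccc2ccc(=O)oc2c1Oc1c(OC(C)C)cc(OC(C)C)c2ccc(=O)oc12 | intermediate
10 | 5,7-dihydroxy-8-[(7-methoxy-2-oxo-2H-chromen-8-yl)oxy]-2H-chromen-2-one | COc1ccc2ccc(=O)oc2c1Oc1c(O)cc(O)c2ccc(=O)oc12 | target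

**Step count and risks**

Total step count: 5. Longest linear sequence: 5 steps (1 → 2 → 4 → 7 → 9 → 10).

Steps most likely to fail:

1. Step 4 (photo-oxidative lactonisation).
   - What may go wrong: the flavin/oxygen system may cleave the electron-rich styrene double bond oxidatively; the carboxylate may close ipso at the isopropoxy-bearing C5 with loss of the alkyl group; or closure at C8a, next to the bulky aryloxy group, may be so slow that the Z-acid only accumulates.
   - Fallback, from 4 and back at 9: O1 is placed on the ring before the pyranone is made. The only ortho C–H of aldehyde 4 is hydroxylated by palladium catalysis through a transient imine directing group (Pd(OAc)2, 4-chloroanthranilic acid, 1-fluoro-2,4,6-trimethylpyridinium triflate, TsOH, AcOH, 90 °C), which should give 2-hydroxy-4,6-diisopropoxy-3-[(7-methoxy-2-oxo-2H-chromen-8-yl)oxy]benzaldehyde F1. Wittig olefination of F1 with ethyl (triphenylphosphoranylidene)acetate in refluxing N,N-diethylaniline should give ethyl (E)-3-{2-hydroxy-4,6-diisopropoxy-3-[(7-methoxy-2-oxo-2H-chromen-8-yl)oxy]phenyl}prop-2-enoate F2, which at that temperature isomerises and lactonises with loss of ethanol to 9.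

2. Step 2 (Ullmann coupling).
   - What may go wrong: oxidative addition of copper to the electron-rich, ortho-alkoxylated bromide may be slower than protodebromination; the phenoxide of 3, flanked by two oxygen substituents, may bind copper as a chelate and stall the cycle; prolonged heating with base may then open the lactone.
   - Fallback, from 2 and back at 4: the polarity of the aryl partner is inverted and the ether is formed oxidatively at room temperature. Miyaura borylation of 2 (B2pin2, PdCl2(dppf), KOAc, dioxane, 85 °C) should give 2,4-diisopropoxy-5-(4,4,5,5-tetramethyl-1,3,2-dioxaborolan-2-yl)benzaldehyde F3. Oxidative cleavage of the pinacol ester (NaIO4, NH4OAc, acetone/H2O, rt) should give (5-formyl-2,4-diisopropoxyphenyl)boronic acid F4. Chan–Lam–Evans coupling of F4 with 3 (Cu(OAc)2, pyridine, 4 Å MS, air, CH2Cl2, rt) should then give 4.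

3. Step 3 (Knoevenagel–Doebner condensation).
   - What may go wrong: piperidine may add to or open the A-ring lactone, and the electron-rich cinnamic acid may decarboxylate further to the styrene in hot pyridine.
   - Fallback, from 4 and back at 7: a base-free olefination at the ester oxidation level. Wittig reaction of 4 with tert-butyl (triphenylphosphoranylidene)acetate (toluene, 80 °C) should give tert-butyl (E)-3-{2,4-diisopropoxy-5-[(7-methoxy-2-oxo-2H-chromen-8-yl)oxy]phenyl}prop-2-enoate F5. Acidolysis of F5 (TFA, CH2Cl2, 0 °C → rt) should release 7 with loss of 2-methylpropene, neither operation touching the lactone or the isopropyl ethers.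

**Further compounds**

F1 | step 4 | 2-hydroxy-4,6-diisopropoxy-3-[(7-methoxy-2-oxo-2H-chromen-8-yl)oxy]benzaldehyde | COc1ccc2ccc(=O)oc2c1Oc1c(O)c(C=O)c(OC(C)C)cc1OC(C)C
F2 | step 4 | ethyl (E)-3-{2-hydroxy-4,6-diisopropoxy-3-[(7-methoxy-2-oxo-2H-chromen-8-yl)oxy]phenyl}prop-2-enoate | CCOC(=O)/C=C/c1c(O)c(Oc2c(OC)ccc3ccc(=O)oc23)c(OC(C)C)cc1OC(C)C
F3 | step 2 | 2,4-diisopropoxy-5-(4,4,5,5-tetramethyl-1,3,2-dioxaborolan-2-yl)benzaldehyde | O=Cc1cc(B2OC(C)(C)C(C)(C)O2)c(OC(C)C)cc1OC(C)C
F4 | step 2 | (5-formyl-2,4-diisopropoxyphenyl)boronic acid | O=Cc1cc(B(O)O)c(OC(C)C)cc1OC(C)C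
F5 | step 3 | tert-butyl (E)-3-{2,4-diisopropoxy-5-[(7-methoxy-2-oxo-2H-chromen-8-yl)oxy]phenyl}prop-2-enoate | COc1ccc2ccc(=O)oc2c1Oc1cc(/C=C/C(=O)OC(C)(C)C)c(OC(C)C)cc1OC(C)C
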